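**Retrosynthetic overview**

1. The target is read as a 13,14-seco-abietane. The C14 acid comes from carbonylation of a Δ7 enol triflate, that is from a C8 ketone; the C13 ketone is carried as the isopropylidene end of a homoprenyl chain and the C18 acid as a CH2OTBS arm.
2. Enabling feature: ring B (C5–C6–C7–C8–C9–C10) is a cyclohexene once C8 is an enol ether (C8=C9). The bonds C6–C7 and C5–C10 are then cut together, in the Diels–Alder sense, into the diene C7=C8–C9=C10 and the alkene C5=C6; because C10 and C5 are joined through C1–C2–C3–C4, the same cycloaddition also closes ring A.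
3. The dienophile C5=C6 sits on the pre-set quaternary C4 and carries a phenylsulfonyl group on C6 as a temporary activating group, expelled later by β-elimination; the diene is made from an ester by carbonyl methylenation.
4. The acyclic triene comes from a C1–C10 B-alkyl Suzuki coupling of an (E)-enol tosylate (alkylated methyl acetoacetate: C8–C13, C15–C17, C20) with a borane holding C1–C6, C18 and C19. C4 is set by asymmetric epoxidation followed by a 1,2-shift with chirality transfer.
5. Ring order: rings A and B are formed together in step 9; no other ring is made or broken.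

Key step: step 9

Remark: abietane numbering is used for the target and, by eventual position, for all intermediates (C4 bears C18 = acid and C19 = methyl, C10 bears C20, C8 bears C14, C9 bears C11–C12–C13(=O)–C15(C16)(C17)); α means the face opposite to the C10 methyl.

**Step 1**
Reactants: 1 pent-1-en-4-yne
Product: 4 (2E)-3-methylhexa-2,5-dien-1-ol, via alkenylalane 2 (not isolated), via lithium alanate 3 (not isolated)
Conditions: Me3Al, Cp2ZrCl2 (20 mol%), CH2Cl2, 0 °C to rt; then n-BuLi, THF/hexane, −78 °C; then (CH2O)n, −78 °C to rt; aq. HCl work-up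
Reagents that add atoms: trimethylaluminium C[Al](C)C; formaldehyde (as paraformaldehyde) C=O
Why: Zirconium-catalysed syn-carboalumination of the terminal alkyne (Negishi carboalumination) puts CH3 on the internal and Al on the terminal carbon, which fixes the (E) geometry, and the alanate is hydroxymethylated with retention while the remote terminal alkene stays inert.

**Step 2**
Reactants: 4 (2E)-3-methylhexa-2,5-dien-1-ol
Product: 5 [(2S,3S)-3-methyl-3-(prop-2-en-1-yl)oxiran-2-yl]methanol
Conditions: Ti(OiPr)4 (cat.), L-(+)-diethyl tartrate (cat.), t-BuOOH, 4 Å MS, CH2Cl2, −20 °C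
Reagents that add atoms: tert-butyl hydroperoxide CC(C)(C)OO
Why: Sharpless asymmetric epoxidation; with L-(+)-diethyl tartrate the titanium-bound (E)-allylic alcohol is epoxidised on the face that gives the (2S,3S) epoxide, and the non-allylic terminal alkene is not touched.

**Step 3**
Reactants: 5 [(2S,3S)-3-methyl-3-(prop-2-en-1-yl)oxiran-2-yl]methanol
Product: 6 tert-butyl(dimethyl){[(2S,3S)-3-methyl-3-(prop-2-en-1-yl)oxiran-2-yl]methoxy}silane
Conditions: TBSCl, imidazole, DMF, 0 °C to rt
Reagents that add atoms: tert-butyl(chloro)dimethylsilane CC(C)(C)[Si](C)(C)Cl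
Why: Standard silylation of the primary alcohol, needed because the siloxymethyl group is the migrating group of step 4.

**Step 4**
Reactants: 6 tert-butyl(dimethyl){[(2S,3S)-3-methyl-3-(prop-2-en-1-yl)oxiran-2-yl]methoxy}silane
Product: 7 (2S)-2-({[tert-butyl(dimethyl)silyl]oxy}methyl)-2-methylpent-4-enal
Conditions: MeAl(OAr)2 (Ar = 4-bromo-2,6-di-tert-butylphenyl), CH2Cl2, −78 °C to −20 °C
Reagents that add atoms: none
Why: Lewis-acid-promoted semipinacol-type rearrangement of a 2,3-epoxy silyl ether: the bulky aluminium aryloxide opens the epoxide at the tertiary carbon and the siloxymethyl group shifts anti to the leaving oxygen, so the epoxide chirality is transferred with inversion to the (S) quaternary aldehyde (future C4 with C19 methyl, C18 arm and C5 aldehyde).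

**Step 5**
Reactants: 7 (2S)-2-({[tert-butyl(dimethyl)silyl]oxy}methyl)-2-methylpent-4-enal
Product: 8 tert-butyl(dimethyl){[(2R,3E)-2-methyl-4-(phenylsulfonyl)-2-(prop-2-en-1-yl)but-3-en-1-yl]oxy}silane
Conditions: (EtO)2P(O)CH2SO2Ph, NaH, THF, 0 °C to rt
Reagents that add atoms: diethyl [(phenylsulfonyl)methyl]phosphonate CCOP(=O)(CS(=O)(=O)c1ccccc1)OCC
Why: Horner–Wadsworth–Emmons olefination of the non-enolisable aldehyde with the sulfonyl-stabilised phosphonate gives the (E)-vinyl sulfone, the activated dienophile C5=C6, and no stereocentre can epimerise.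

**Step 6**
Reactants: 9 methyl 3-oxobutanoate; 10 5-bromo-2-methylpent-2-ene
Product: 11 methyl 2-acetyl-6-methylhept-5-enoate (racemic)
Conditions: NaH, THF/DMF, 0 °C; then 10, NaI (cat.), 60 °C
Reagents that add atoms: none
Why: C-alkylation of the acetoacetate sodium enolate (acetoacetic ester alkylation) installs the C11–C17 side chain, whose isopropylidene end is the masked C13 ketone.

**Step 7**
Reactants: 11 methyl 2-acetyl-6-methylhept-5-enoate
Product: 12 methyl (2E)-3-{[(4-methylphenyl)sulfonyl]oxy}-2-(4-methylpent-3-en-1-yl)but-2-enoate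
Conditions: TsCl, Me2N(CH2)6NMe2, MeCN, 0 °C (no lithium salt)
Reagents that add atoms: 4-methylbenzenesulfonyl chloride Cc1ccc(cc1)S(=O)(=O)Cl
Why: O-sulfonylation of the β-keto ester under non-chelating amine conditions gives the (E)-enol tosylate (tosylate trans to the ester), the geometry that later places the tether trans to C8.

**Step 8**
Reactants: 8 vinyl sulfone; 12 (E)-enol tosylate
Product: 14 methyl (2E,7R,8E)-7-({[tert-butyl(dimethyl)silyl]oxy}methyl)-3,7-dimethyl-2-(4-methylpent-3-en-1-yl)-9-(phenylsulfonyl)nona-2,8-dienoate, via alkylborane 13 (not isolated)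
Conditions: 9-BBN-H, THF, 0 °C to rt; then 12, Pd(OAc)2 (5 mol%), SPhos (10 mol%), K3PO4 (aq), THF, 50 °C
Reagents that add atoms: none
Why: Anti-Markovnikov hydroboration of the only unhindered terminal alkene (the vinyl sulfone is electron-poor and 1,2-disubstituted) followed by B-alkyl Suzuki–Miyaura coupling with the activated enol tosylate, which proceeds with retention of the alkene geometry and joins C1 to C10.

**Step 9**
Reactants: 14 tetrasubstituted (E)-enoate
Product: 16 cycloadduct (trans-fused rings A and B; 8-methoxy Δ8 enol ether; 6α-phenylsulfonyl; 5α-H; 10β-CH3; 4β-CH3; 4α-CH2OTBS; 9-(4-methylpent-3-en-1-yl)), via methoxydiene 15 (not isolated)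
Conditions: Cp2TiMe2 (3 equiv), toluene, 70 °C, dark; filtration through basic alumina; then toluene (0.01 M), BHT, Et3N (trace), 130 °C, sealed tube
Reagents that add atoms: dimethyltitanocene C[Ti](C)(C1C=CC=C1)C1C=CC=C1
Why: Methylenation of the ester carbonyl by the titanium methylidene formed from Cp2TiMe2 gives the 2-methoxy-1,3-diene 15, whose C7=C8–C9=C10 unit then adds thermally and suprafacially across the tethered (E)-vinyl sulfone C5=C6 in a concerted but asynchronous type 1 intramolecular Diels–Alder reaction; the closest known reaction types are the methylenation of α,β-unsaturated esters to 2-alkoxydienes and the thermal cyclisation of sulfonyl-activated 1,3,9-decatrienes. Ring B closes as the [4+2] cyclohexene through the new bonds C6–C7 and C5–C10, and ring A closes in the same event as the six-membered tether ring C10–C1–C2–C3–C4–C5 through the C5–C10 bond, which gives the fused decalin. C10 becomes quaternary with a fixed relation to C5 because the (E) geometry of 14 places the tether outside and the methyl inside on the diene terminus, and the chair-like tether with diene and dienophile both equatorial and the sulfone endo should give the trans ring fusion (C5–H anti to the C10 methyl). The absolute sense is passed on from C4: its silyloxymethyl arm, the larger group with more free rotamers in the open position, should lie anti to the forming C5–C10 bond (equatorial) and its methyl inside, which makes C19 axial and syn to C20; the size difference is modest, so this is the weakest control element of the route. C6 is formed trans to C4 as a consequence of the (E) dienophile and is erased in step 10, while C9 stays sp2 until step 10. The step therefore needs trans over cis fusion and the C4-matched face, both of which rest on the chair tether and on the size difference at C4, while the regiochemistry is enforced by the tether and the reactivity by the sulfone.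

**Step 10**
Reactants: 16 cycloadduct
Product: 18 Δ6-8-enone (5α-H; 9α-H; 10β-CH3; 4β-CH3; 4α-CH2OTBS; 9β-(4-methylpent-3-en-1-yl)), via sulfonyl ketone 17 (not isolated)
Conditions: 0.1 M aq. oxalic acid, THF, 0 °C; then DBU, CH2Cl2, 0 °C to rt
Reagents that add atoms: water O
Why: Mild acid hydrolysis of the enol ether (C-protonation of C9 on the α face, anti to the C10 methyl, gives the equatorial side chain, which is also the thermodynamic epimer next to the ketone) and E1cB loss of benzenesulfinate from the β-sulfonyl ketone give the enone, so the sulfone has served as a traceless activating group.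

**Step 11**
Reactants: 18 Δ6-8-enone
Product: 20 Δ7-8-enol triflate (4α-CH2OTBS; homoprenyl side chain), via lithium enolate 19 (not isolated)
Conditions: LiBH(s-Bu)3, THF, −78 °C; then PhNTf2, −78 °C to 0 °C
Reagents that add atoms: N-phenylbis(trifluoromethanesulfonimide) FC(F)(F)S(=O)(=O)N(c1ccccc1)S(=O)(=O)C(F)(F)F
Why: Conjugate (1,4) reduction of the β-unsubstituted cyclohexenone by the hindered borohydride gives the Δ7 enolate regiospecifically and O-triflation traps it (reductive enol triflation); C9 is not part of the enolate and keeps its configuration.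

**Step 12**
Reactants: 20 Δ7-8-enol triflate
Product: 22 13-hydroxy enol triflate (both C13 epimers; 4α-CH2OTBS), via alkylborane 21 (not isolated)
Conditions: BH3·SMe2 (1 equiv), THF, 0 °C; then H2O2 (30%), 1 M NaOH, 0 °C
Reagents that add atoms: hydrogen peroxide OO
Why: Hydroboration–oxidation; borane adds to the electron-rich trisubstituted alkene with boron on the less substituted C13 while the electron-poor, hindered enol triflate is left, and the new C13 centre is of no consequence because it is oxidised in step 13.

**Step 13**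
Reactants: 22 13-hydroxy enol triflate
Product: 24 13-oxo-18-oic acid enol triflate, via keto alcohol 23 (not isolated)
Conditions: CrO3, H2SO4, H2O/acetone, 0 °C to rt
Reagents that add atoms: water O
Why: Jones oxidation; the secondary alcohol gives the C13 ketone, and the aqueous acid cleaves the primary silyl ether whose alcohol is oxidised through the aldehyde hydrate to the C18 acid, the enol triflate being stable to acid and chromic acid.

**Step 14**
Reactants: 24 13-oxo-18-oic acid enol triflate
Product: 25 13-oxo-13,14-seco-abiet-7-ene-14,18-dioic acid (target)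
Conditions: Pd(OAc)2 (5 mol%), PPh3 (10 mol%), CO (1 atm), KOAc, DMF/H2O, 60 °C; acidic work-up
Reagents that add atoms: carbon monoxide [C-]#[O+]; water O
Why: Palladium-catalysed hydroxycarbonylation of the enol triflate (oxidative addition of zerovalent palladium, CO insertion, capture of the acyl palladium by acetate and water) gives the α,β-unsaturated C14 acid with the double bond held at C7=C8 and no stereocentre touched.

**Compound list**

1 | pent-1-en-4-yne | C=CCC#C | starting material
2 | dimethyl[(1E)-2-methylpenta-1,4-dien-1-yl]alane | C=CC/C(C)=C/[Al](C)C | intermediate (not isolated)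
3 | lithium butyl(dimethyl)[(1E)-2-methylpenta-1,4-dien-1-yl]aluminate | [Li+].C=CC/C(C)=C/[Al-](C)(C)CCCC | intermediate (not isolated)
4 | (2E)-3-methylhexa-2,5-dien-1-ol | C=CC/C(C)=C/CO | intermediate
5 | [(2S,3S)-3-methyl-3-(prop-2-en-1-yl)oxiran-2-yl]methanol | C=CC[C@]1(C)O[C@H]1CO | intermediate
6 | tert-butyl(dimethyl){[(2S,3S)-3-methyl-3-(prop-2-en-1-yl)oxiran-2-yl]methoxy}silane | C=CC[C@]1(C)O[C@H]1CO[Si](C)(C)C(C)(C)C | intermediate
7 | (2S)-2-({[tert-butyl(dimethyl)silyl]oxy}methyl)-2-methylpent-4-enal | O=C[C@](C)(CO[Si](C)(C)C(C)(C)C)CC=C | intermediate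
8 | tert-butyl(dimethyl){[(2R,3E)-2-methyl-4-(phenylsulfonyl)-2-(prop-2-en-1-yl)but-3-en-1-yl]oxy}silane | O=S(=O)(c1ccccc1)/C=C/[C@](C)(CO[Si](C)(C)C(C)(C)C)CC=C | intermediate
9 | methyl 3-oxobutanoate (methyl acetoacetate) | COC(=O)CC(C)=O | starting material
10 | 5-bromo-2-methylpent-2-ene | CC(C)=CCCBr | starting material
11 | methyl 2-acetyl-6-methylhept-5-enoate (racemic) | COC(=O)C(CCC=C(C)C)C(C)=O | intermediate
12 | methyl (2E)-3-{[(4-methylphenyl)sulfonyl]oxy}-2-(4-methylpent-3-en-1-yl)but-2-enoate | COC(=O)/C(CCC=C(C)C)=C(C)/OS(=O)(=O)c1ccc(C)cc1 | intermediate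
13 | 9-[(4R,5E)-4-({[tert-butyl(dimethyl)silyl]oxy}methyl)-4-methyl-6-(phenylsulfonyl)hex-5-en-1-yl]-9-borabicyclo[3.3.1]nonane | O=S(=O)(c1ccccc1)/C=C/[C@](C)(CO[Si](C)(C)C(C)(C)C)CCCB1C2CCCC1CCC2 | intermediate (not isolated)
14 | methyl (2E,7R,8E)-7-({[tert-butyl(dimethyl)silyl]oxy}methyl)-3,7-dimethyl-2-(4-methylpent-3-en-1-yl)-9-(phenylsulfonyl)nona-2,8-dienoate | COC(=O)/C(CCC=C(C)C)=C(C)/CCC[C@@](C)(CO[Si](C)(C)C(C)(C)C)/C=C/S(=O)(=O)c1ccccc1 | intermediate
15 | 2-methoxydiene: 14 with the ester C=O replaced by C=CH2 (C7=C8(OCH3)–C9=C10, C1 trans to C8) | C=C(OC)/C(CCC=C(C)C)=C(C)/CCC[C@@](C)(CO[Si](C)(C)C(C)(C)C)/C=C/S(=O)(=O)c1ccccc1 | intermediate (not isolated)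
16 | cycloadduct: trans-fused decalin; 8-methoxy Δ8 enol ether; 6α-phenylsulfonyl; 5α-H; 10β-CH3; 4β-CH3; 4α-CH2OTBS; 9-(4-methylpent-3-en-1-yl) | CC(C)=CCCC1=C(OC)C[C@H](S(=O)(=O)c3ccccc3)[C@@H]2[C@]1(C)CCC[C@@]2(C)CO[Si](C)(C)C(C)(C)C | intermediate
17 | 8-ketone with 6α-phenylsulfonyl; 9α-H; otherwise as 16 | CC(C)=CCC[C@H]1C(=O)C[C@H](S(=O)(=O)c3ccccc3)[C@@H]2[C@]1(C)CCC[C@@]2(C)CO[Si](C)(C)C(C)(C)C | intermediate (not isolated)
18 | Δ6-8-enone; 5α-H; 9α-H; 10β-CH3; 4β-CH3; 4α-CH2OTBS; 9β-(4-methylpent-3-en-1-yl) | CC(C)=CCC[C@H]1C(=O)C=C[C@@H]2[C@]1(C)CCC[C@@]2(C)CO[Si](C)(C)C(C)(C)C | intermediate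
19 | lithium Δ7-8-enolate of the 6,7-dihydro ketone | CC(C)=CCC[C@H]1C(O[Li])=CC[C@@H]2[C@]1(C)CCC[C@@]2(C)CO[Si](C)(C)C(C)(C)C | intermediate (not isolated)
20 | Δ7-8-enol triflate; 4α-CH2OTBS; 9β-(4-methylpent-3-en-1-yl) | CC(C)=CCC[C@H]1C(OS(=O)(=O)C(F)(F)F)=CC[C@@H]2[C@]1(C)CCC[C@@]2(C)CO[Si](C)(C)C(C)(C)C | intermediate
21 | C13 alkylborane of 20 (drawn as the monoalkylborane) | CC(C)C(B)CC[C@H]1C(OS(=O)(=O)C(F)(F)F)=CC[C@@H]2[C@]1(C)CCC[C@@]2(C)CO[Si](C)(C)C(C)(C)C | intermediate (not isolated)
22 | 13-hydroxy Δ7-8-enol triflate; 4α-CH2OTBS (both C13 epimers) | CC(C)C(O)CC[C@H]1C(OS(=O)(=O)C(F)(F)F)=CC[C@@H]2[C@]1(C)CCC[C@@]2(C)CO[Si](C)(C)C(C)(C)C | intermediate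
23 | 13-oxo-18-hydroxy Δ7-8-enol triflate | CC(C)C(=O)CC[C@H]1C(OS(=O)(=O)C(F)(F)F)=CC[C@@H]2[C@]1(C)CCC[C@@]2(C)CO | intermediate (not isolated)
24 | 13-oxo-8-{[(trifluoromethyl)sulfonyl]oxy}-13,14-seco-14-norabiet-7-en-18-oic acid | CC(C)C(=O)CC[C@H]1C(OS(=O)(=O)C(F)(F)F)=CC[C@@H]2[C@]1(C)CCC[C@@]2(C)C(=O)O | intermediate
25 | 13-oxo-13,14-seco-abiet-7-ene-14,18-dioic acid | CC(C)C(=O)CC[C@H]1C(C(=O)O)=CC[C@@H]2[C@]1(C)CCC[C@@]2(C)C(=O)O | target

**Step count and risks**

Total step count: 14. Longest linear sequence: 12 steps (steps 1–5 and 8–14).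

Steps most likely to fail:

1. Step 9. The methylenation of the hindered, twisted ester may stall, and the acid-labile methoxydiene may be lost on the titanium residues before it cyclises. The thermal cycloaddition may also leak into the cis-fused series or into the C4-mismatched face, because methyl and silyloxymethyl differ only modestly in size. Fallback (sets out from 8 and 10, with acetylacetone as an extra purchased reagent, and returns at 18): the diene is made by soft enolisation of a ketone instead of by carbonyl methylenation, which gives an isolable diene that can be purified and cyclised under separate conditions. Acetylacetone is C-alkylated with bromide 10 (K2CO3, NaI, acetone) to 3-(4-methylpent-3-en-1-yl)pentane-2,4-dione F1. F1 is O-tosylated under the non-chelating conditions of step 7 to (2E)-3-(4-methylpent-3-en-1-yl)-4-oxopent-2-en-2-yl 4-methylbenzenesulfonate F2. Borane 13 (from 8 as in step 8) is coupled with F2 to the methyl ketone (3E,8R,9E)-8-({[tert-butyl(dimethyl)silyl]oxy}methyl)-4,8-dimethyl-3-(4-methylpent-3-en-1-yl)-10-(phenylsulfonyl)deca-3,9-dien-2-one F3. TBSOTf and Et3N at −78 °C give the 2-silyloxydiene F4, which is heated in toluene to the silyl enol ether cycloadduct F5. Buffered TBAF and then DBU take F5 through ketone 17 to enone 18. This fallback answers the diene-formation failure; it does not by itself change the C4 facial bias.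

2. Step 8. Transmetalation and oxidative addition at the hindered, fully substituted enol tosylate may be slow, with protodeboronation competing, and the aqueous base may erode the (E) geometry or hydrolyse the β-tosyloxy enoate by addition–elimination. Fallback (sets out from 8 through borane 13 and returns at 14): a base-free Negishi coupling. Borane 13 is iodinated (I2, NaOMe, MeOH) to tert-butyl{[(2R,3E)-2-(3-iodopropyl)-2-methyl-4-(phenylsulfonyl)but-3-en-1-yl]oxy}dimethylsilane F6. Zinc insertion (Zn, LiCl, THF) gives the alkylzinc iodide F7, which is coupled with tosylate 12 (Pd(OAc)2, SPhos, THF) to enoate 14.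

3. Step 11. Hydride delivery to C6 is hindered by the neighbouring quaternary C4, so 1,2-reduction of the carbonyl may compete with the conjugate reduction, and the hindered enolate may be triflated incompletely. Fallback (sets out from 18 and returns at 20): copper hydride conjugate hydrosilylation. [(Ph3P)CuH]6 (cat.) and PhMe2SiH in toluene give the Δ7 dimethyl(phenyl)silyl enol ether F8. MeLi (THF, 0 °C) then releases lithium enolate 19, which is triflated with PhNTf2 to 20.

**Further compounds**

F1 | step 9 | 3-(4-methylpent-3-en-1-yl)pentane-2,4-dione | CC(=O)C(CCC=C(C)C)C(C)=O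
F2 | step 9 | (2E)-3-(4-methylpent-3-en-1-yl)-4-oxopent-2-en-2-yl 4-methylbenzenesulfonate | CC(=O)/C(CCC=C(C)C)=C(C)/OS(=O)(=O)c1ccc(C)cc1
F3 | step 9 | (3E,8R,9E)-8-({[tert-butyl(dimethyl)silyl]oxy}methyl)-4,8-dimethyl-3-(4-methylpent-3-en-1-yl)-10-(phenylsulfonyl)deca-3,9-dien-2-one | CC(=O)/C(CCC=C(C)C)=C(C)/CCC[C@@](C)(CO[Si](C)(C)C(C)(C)C)/C=C/S(=O)(=O)c1ccccc1
F4 | step 9 | 2-(tert-butyldimethylsilyloxy)diene from F3 (C7=C8(OTBS)–C9=C10) | C=C(O[Si](C)(C)C(C)(C)C)/C(CCC=C(C)C)=C(C)/CCC[C@@](C)(CO[Si](C)(C)C(C)(C)C)/C=C/S(=O)(=O)c1ccccc1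
F5 | step 9 | cycloadduct as 16 with OTBS in place of OCH3 at C8 | CC(C)=CCCC1=C(O[Si](C)(C)C(C)(C)C)C[C@H](S(=O)(=O)c3ccccc3)[C@@H]2[C@]1(C)CCC[C@@]2(C)CO[Si](C)(C)C(C)(C)C
F6 | step 8 | tert-butyl{[(2R,3E)-2-(3-iodopropyl)-2-methyl-4-(phenylsulfonyl)but-3-en-1-yl]oxy}dimethylsilane | O=S(=O)(c1ccccc1)/C=C/[C@](C)(CO[Si](C)(C)C(C)(C)C)CCCI
F7 | step 8 | alkylzinc iodide from F6 | I[Zn]CCC[C@@](C)(CO[Si](C)(C)C(C)(C)C)/C=C/S(=O)(=O)c1ccccc1
F8 | step 11 | Δ7-8-enol dimethyl(phenyl)silyl ether of the 6,7-dihydro ketone | CC(C)=CCC[C@H]1C(O[Si](C)(C)c3ccccc3)=CC[C@@H]2[C@]1(C)CCC[C@@]2(C)CO[Si](C)(C)C(C)(C)C
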